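**Plan**

- Retrosynthesis: the C3 ester C–O bond is cut first (acid from (S)-2-methylbutan-1-ol), then the C7 hydroxyl is removed (diosphenol back to the 9-en-8-one), then ring A is opened at C1–C2 (vinylogous aldol). After that C2–C3 (vinyl ketone from an amide) and C4–C5 (ester-enolate Claisen) are cut, which leaves 2,3-dimethylcyclohex-2-en-1-one.
- Forward: ring B is the starting cyclohexenone; the C4–C3–C2 chain is grown on its quaternary carbon C5; ring A closes by C1–C2 bond formation; the dienoate is attached afterwards and C7 is oxygenated last.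
- Enabling feature: C1 is the γ-carbon (a methyl group on C10) of the C8=O/C9=C10 enone of ring B and C2 is a carbinol carbon, so C1–C2 is a vinylogous aldol bond. C5 is quaternary, so no other γ-position can enolise.
- Stereochemistry: the C9 carbinol comes from a CBS reduction and is relayed suprafacially to C5 and, through the chair of the (E)-ketene acetal, to C4. C3 comes from a Felkin–Anh reduction next to C4, C2 from the ring closure under control of the axial C3 oxygen, and C6′ from the chiral pool.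

Key step: step 10

Remark: C-numbers in the text follow the decalin numbering of the target (C1–C10, carbonyl at C8, methyl groups on C4 and C5); 17 and 32 each carry one centre that the next operation destroys and are taken on as epimer mixtures.

**Route**

Step 1
Reactants: 1 2,3-dimethylcyclohex-2-en-1-one
Product: 2 (1R)-2,3-dimethylcyclohex-2-en-1-ol
Conditions: (S)-2-methyl-CBS-oxazaborolidine [(S)-1-methyl-3,3-diphenyltetrahydro-1H,3H-pyrrolo[1,2-c][1,3,2]oxazaborole] (10 mol %), BH3·SMe2, THF, −20 °C; MeOH quench, aqueous work-up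
Reagents that add atoms: none
Why: Corey–Bakshi–Shibata reduction: the oxazaborolidine binds the carbonyl anti to the bulkier 2-methylalkenyl flank and delivers hydride 1,2 to one face, which should set the (R)-carbinol centre that is later relayed to C5.

Step 2
Reactants: 2 (1R)-2,3-dimethylcyclohex-2-en-1-ol; 3 propanoyl chloride
Product: 4 (1R)-2,3-dimethylcyclohex-2-en-1-yl propanoate
Conditions: Et3N, DMAP (cat.), CH2Cl2, 0 °C
Reagents that add atoms: propanoyl chloride (3), CCC(=O)Cl
Why: DMAP-catalysed acylation of a secondary allylic alcohol by an acid chloride, which touches no stereocentre.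

Step 3
Reactants: 4 (1R)-2,3-dimethylcyclohex-2-en-1-yl propanoate
Product: 8 (2R)-2-[(1R)-1,2-dimethylcyclohex-2-en-1-yl]propanoic acid, via lithium enolate 5 (not isolated), via silyl ketene acetal 6 (not isolated), via trimethylsilyl ester 7 (not isolated)
Conditions: LiN(i-Pr)2, THF, −78 °C; Me3SiCl, −78 °C → rt, then 60 °C; 1 M HCl work-up
Reagents that add atoms: none
Why: Ireland–Claisen rearrangement: kinetic enolisation in THF gives the (E)-silyl ketene acetal, whose [3,3] shift through a chair (α-methyl turned away from the ring) forms C4–C5 on the face that carried the C–O bond, so the carbinol configuration is transferred to quaternary C5 and the ketene acetal geometry sets C4 (methyl groups cis in the later ring A); the minor (Z)-isomer is expected to react through a boat and converge on the same acid.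

Step 4
Reactants: 8 (2R)-2-[(1R)-1,2-dimethylcyclohex-2-en-1-yl]propanoic acid
Product: 10 (2R)-2-[(1R)-1,2-dimethylcyclohex-2-en-1-yl]-N-methoxy-N-methylpropanamide, via acid chloride 9 (not isolated)
Conditions: (COCl)2, DMF (cat.), CH2Cl2, 0 °C → rt; then MeNH(OMe)·HCl, pyridine, CH2Cl2, 0 °C → rt
Reagents that add atoms: N,O-dimethylhydroxylamine hydrochloride, CNOC.Cl
Why: Acid chloride formation followed by aminolysis is the dependable way to a Weinreb amide from a hindered acid, and C4 is not enolised under these conditions.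

Step 5
Reactants: 10 (2R)-2-[(1R)-1,2-dimethylcyclohex-2-en-1-yl]-N-methoxy-N-methylpropanamide; 11 vinylmagnesium bromide
Product: 13 (4R)-4-[(1R)-1,2-dimethylcyclohex-2-en-1-yl]pent-1-en-3-one, via magnesium alkoxide adduct 12 (not isolated)
Conditions: CH2=CHMgBr, THF, 0 °C → rt; inverse quench into cold 1 M HCl
Reagents that add atoms: vinylmagnesium bromide (11), C=C[Mg]Br
Why: Weinreb ketone synthesis: the chelated adduct 12 resists a second addition and collapses to the vinyl ketone only on acidic quench, which also keeps the liberated amine from adding to the new enone.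

Step 6
Reactants: 13 (4R)-4-[(1R)-1,2-dimethylcyclohex-2-en-1-yl]pent-1-en-3-one
Product: 14 (3S,4R)-4-[(1R)-1,2-dimethylcyclohex-2-en-1-yl]pent-1-en-3-ol
Conditions: NaBH4, CeCl3·7H2O, MeOH, −78 °C
Reagents that add atoms: none
Why: Luche 1,2-reduction under Felkin–Anh control by C4 (hydride anti to the quaternary ring carbon) should give the 3,4-anti alcohol, which is the C3 configuration of the target (C3–O cis to the C4 methyl group once ring A exists).

Step 7
Reactants: 14 (3S,4R)-4-[(1R)-1,2-dimethylcyclohex-2-en-1-yl]pent-1-en-3-ol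
Product: 15 {[(3S,4R)-4-[(1R)-1,2-dimethylcyclohex-2-en-1-yl]pent-1-en-3-yl]oxy}triethylsilane
Conditions: Et3SiOTf, 2,6-lutidine, CH2Cl2, −78 °C
Reagents that add atoms: triethylsilyl trifluoromethanesulfonate, CC[Si](CC)(CC)OS(=O)(=O)C(F)(F)F
Why: Silyl triflate silylation of a hindered secondary alcohol; TES is chosen because it survives the next three steps, cannot chelate, and can later be cleaved beside a TBS ether.

Step 8
Reactants: 15 {[(3S,4R)-4-[(1R)-1,2-dimethylcyclohex-2-en-1-yl]pent-1-en-3-yl]oxy}triethylsilane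
Product: 16 (4R)-3,4-dimethyl-4-{(2R,3S)-3-[(triethylsilyl)oxy]pent-4-en-2-yl}cyclohex-2-en-1-one
Conditions: CrO3, 3,5-dimethylpyrazole, CH2Cl2, −20 °C
Reagents that add atoms: chromium trioxide, O=[Cr](=O)=O
Why: Allylic oxidation with the CrO3·3,5-dimethylpyrazole complex attacks the ring methylene next to the electron-rich trisubstituted alkene (the other ring allylic position is quaternary C5 and the methyl group is less reactive), giving the C8 ketone conjugated with C9=C10 while the monosubstituted vinyl group and the silyl ether should persist.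

Step 9
Reactants: 16 (4R)-3,4-dimethyl-4-{(2R,3S)-3-[(triethylsilyl)oxy]pent-4-en-2-yl}cyclohex-2-en-1-one
Product: 18 (2R,3R)-3-[(1R)-1,2-dimethyl-4-oxocyclohex-2-en-1-yl]-2-[(triethylsilyl)oxy]butanal, via diol 17 (not isolated)
Conditions: OsO4 (cat.), NaIO4, 2,6-lutidine, 1,4-dioxane/H2O, rt
Reagents that add atoms: osmium tetroxide, O=[Os](=O)(=O)=O; sodium periodate (reoxidant), [Na+].[O-]I(=O)(=O)=O
Why: Lemieux–Johnson cleavage: OsO4 dihydroxylates the terminal vinyl group much faster than the hindered, electron-poor enone C=C, and periodate cleaves diol 17 to the α-silyloxy aldehyde under buffered conditions that should leave C3 untouched.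

Step 10
Reactants: 18 (2R,3R)-3-[(1R)-1,2-dimethyl-4-oxocyclohex-2-en-1-yl]-2-[(triethylsilyl)oxy]butanal
Product: 20 (4aR,5R,6R,7R)-7-{[tert-butyl(dimethyl)silyl]oxy}-4a,5-dimethyl-6-[(triethylsilyl)oxy]-4,4a,5,6,7,8-hexahydronaphthalen-2(3H)-one, via silyl dienol ether 19 (not isolated)
Conditions: t-BuMe2SiOTf (1.3 equiv), 2,6-lutidine (1.5 equiv), CH2Cl2, −78 → −20 °C; aq. NaHCO3
Reagents that add atoms: tert-butyldimethylsilyl trifluoromethanesulfonate, CC(C)(C)[Si](C)(C)OS(=O)(=O)C(F)(F)F
Why: Proposed new method: t-BuMe2SiOTf silylates the enone oxygen and 2,6-lutidine removes a proton reversibly, so that the extended silyl dienol ether 19 (exocyclic C10=C1; the other γ-carbon, C5, is quaternary) is available, and its terminus C1 adds to the silyl-activated aldehyde carbon C2, which restores the C9=C10 enone and leaves the new C2 oxygen as its TBS ether. The closest known reactions are the vinylogous Mukaiyama aldol addition of preformed silyl dienol ethers of γ-methyl enones and the one-pot silyl triflate/amine Mukaiyama aldol of simple ketones; their intramolecular, vinylogous combination is the untested element. Ring A closes in a 6-(enolendo)-exo-trig mode through a chair. The new stereocentre C2 is controlled by the C3 silyloxy group: ring B holds the C5 methyl group axial on the forming ring, which puts the C4 methyl group equatorial and the C3–O bond axial, and the activated C=O should align anti to that bond (Cornforth-type dipole opposition, no chelation possible at silicon), placing the C2 oxygen axial and trans to the C3 oxygen (7R in 20). The step needs γ- over α′-reactivity and an untouched aldehyde α-centre: attack from C7 would require a bridged bicyclo[3.3.1]nonane transition state with the branched chain axial, the aldehyde α-hydrogen is tertiary and flanked by the silyloxy group and the C4 branch, and only a slight excess of silyl triflate is used so that the product enone is not enolised in turn.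

Step 11
Reactants: 20 (4aR,5R,6R,7R)-7-{[tert-butyl(dimethyl)silyl]oxy}-4a,5-dimethyl-6-[(triethylsilyl)oxy]-4,4a,5,6,7,8-hexahydronaphthalen-2(3H)-one
Product: 21 (4aR,5R,6R,7R)-7-{[tert-butyl(dimethyl)silyl]oxy}-6-hydroxy-4a,5-dimethyl-4,4a,5,6,7,8-hexahydronaphthalen-2(3H)-one
Conditions: pyridinium p-toluenesulfonate (cat.), MeOH/CH2Cl2, 0 °C
Reagents that add atoms: none
Why: Acid-catalysed methanolysis discriminates silyl ethers by size, so the TES ether should be cleaved far faster than the TBS ether and only the C3 hydroxyl is freed.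

Step 12
Reactants: 22 (2S)-2-methylbutan-1-ol
Product: 23 (2S)-2-methylbutanal
Conditions: 2,2,6,6-tetramethylpiperidin-1-oxyl (cat.), KBr (cat.), NaOCl, aq. NaHCO3, CH2Cl2, 0 °C; distillation
Reagents that add atoms: none
Why: Anelli oxidation (oxoammonium-mediated) stops at the aldehyde and, under the buffered two-phase conditions, is expected to leave the α-stereocentre intact.

Step 13
Reactants: 23 (2S)-2-methylbutanal; 24 triethyl (E)-4-phosphonocrotonate
Product: 26 ethyl (2E,4E,6S)-6-methylocta-2,4-dienoate, via lithiated phosphonate 25 (not isolated)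
Conditions: LiN(SiMe3)2, THF, −78 °C; then 23, −78 → 0 °C
Reagents that add atoms: triethyl (E)-4-phosphonocrotonate (24), CCOC(=O)/C=C/CP(=O)(OCC)OCC
Why: Vinylogous Horner–Wadsworth–Emmons olefination: the stabilised phosphonate anion should give the (4E) alkene while the (2E) geometry is carried in the reagent, and the low temperature protects the α-stereocentre of the aldehyde.

Step 14
Reactants: 26 ethyl (2E,4E,6S)-6-methylocta-2,4-dienoate
Product: 28 (2E,4E,6S)-6-methylocta-2,4-dienoic acid, via lithium carboxylate 27 (not isolated)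
Conditions: LiOH·H2O, THF/MeOH/H2O, rt; then 1 M HCl
Reagents that add atoms: lithium hydroxide monohydrate, [Li+].[OH-].O
Why: Saponification of an unhindered ethyl ester, in which the remote C6 centre is not acidic.

Step 15
Reactants: 21 (4aR,5R,6R,7R)-7-{[tert-butyl(dimethyl)silyl]oxy}-6-hydroxy-4a,5-dimethyl-4,4a,5,6,7,8-hexahydronaphthalen-2(3H)-one; 28 (2E,4E,6S)-6-methylocta-2,4-dienoic acid
Product: 30 (1R,2R,3R,8aR)-3-{[tert-butyl(dimethyl)silyl]oxy}-1,8a-dimethyl-6-oxo-1,2,3,4,6,7,8,8a-octahydronaphthalen-2-yl (2E,4E,6S)-6-methylocta-2,4-dienoate, via mixed anhydride 29 (not isolated)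
Conditions: 2,4,6-trichlorobenzoyl chloride, Et3N, toluene, rt; then 21, DMAP, toluene, rt → 40 °C
Reagents that add atoms: (2E,4E,6S)-6-methylocta-2,4-dienoic acid (28), CC[C@H](C)/C=C/C=C/C(=O)O
Why: Yamaguchi esterification: DMAP transfers the dienoyl group from mixed anhydride 29 to the hindered axial C3 hydroxyl, and the neighbouring TBS ether cannot migrate without an alkoxide.

Step 16
Reactants: 30 (1R,2R,3R,8aR)-3-{[tert-butyl(dimethyl)silyl]oxy}-1,8a-dimethyl-6-oxo-1,2,3,4,6,7,8,8a-octahydronaphthalen-2-yl (2E,4E,6S)-6-methylocta-2,4-dienoate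
Product: 32 (1R,2R,3R,7RS,8aR)-3-{[tert-butyl(dimethyl)silyl]oxy}-7-hydroxy-1,8a-dimethyl-6-oxo-1,2,3,4,6,7,8,8a-octahydronaphthalen-2-yl (2E,4E,6S)-6-methylocta-2,4-dienoate, via sodium dienolate 31 (not isolated)
Conditions: NaN(SiMe3)2, THF, −78 °C (ketone added to base); then 3-phenyl-2-(phenylsulfonyl)oxaziridine, −78 °C; aq. NH4Cl
Reagents that add atoms: 3-phenyl-2-(phenylsulfonyl)oxaziridine, O=S(=O)(N1OC1c1ccccc1)c1ccccc1
Why: Kinetic deprotonation by a hindered amide base occurs at the α′-methylene C7 (cross-conjugated enolate 31), and electrophilic oxygen transfer from the N-sulfonyloxaziridine (Davis-type enolate hydroxylation) gives the α′-hydroxy enone, whose new C7 centre is removed in the next step.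

Step 17
Reactants: 32 (1R,2R,3R,7RS,8aR)-3-{[tert-butyl(dimethyl)silyl]oxy}-7-hydroxy-1,8a-dimethyl-6-oxo-1,2,3,4,6,7,8,8a-octahydronaphthalen-2-yl (2E,4E,6S)-6-methylocta-2,4-dienoate
Product: 34 (1R,2R,3R,8aS)-3-{[tert-butyl(dimethyl)silyl]oxy}-7-hydroxy-1,8a-dimethyl-6-oxo-1,2,3,4,6,8a-hexahydronaphthalen-2-yl (2E,4E,6S)-6-methylocta-2,4-dienoate, via diketone 33 (not isolated)
Conditions: Dess–Martin periodinane, CH2Cl2, rt
Reagents that add atoms: none
Why: Dess–Martin oxidation of the acyloin gives the 7,8-dione 33, which can enolise only towards C6 and should therefore settle as the cross-conjugated diosphenol; the C2 hydroxyl is still silylated and cannot be oxidised.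

Step 18
Reactants: 34 (1R,2R,3R,8aS)-3-{[tert-butyl(dimethyl)silyl]oxy}-7-hydroxy-1,8a-dimethyl-6-oxo-1,2,3,4,6,8a-hexahydronaphthalen-2-yl (2E,4E,6S)-6-methylocta-2,4-dienoate
Product: 35 septeremophilane G, (1R,2R,3R,8aS)-3,7-dihydroxy-1,8a-dimethyl-6-oxo-1,2,3,4,6,8a-hexahydronaphthalen-2-yl (2E,4E,6S)-6-methylocta-2,4-dienoate
Conditions: HF·pyridine, pyridine/THF, 0 °C → rt
Reagents that add atoms: none
Why: Fluoride-mediated desilylation under buffered, mildly acidic conditions removes the secondary TBS ether; the trans-diaxial C2/C3 oxygens disfavour acyl migration and no base is present to eliminate the C2 hydroxyl.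

**Compound list**

1 | 2,3-dimethylcyclohex-2-en-1-one | CC1=C(C)C(=O)CCC1 | starting material
2 | (1R)-2,3-dimethylcyclohex-2-en-1-ol | O[C@@H]1CCCC(C)=C1C | intermediate
3 | propanoyl chloride | CCC(=O)Cl | starting material
4 | (1R)-2,3-dimethylcyclohex-2-en-1-yl propanoate | CCC(=O)O[C@@H]1CCCC(C)=C1C | intermediate
5 | lithium enolate of 4, methyl cis to the cyclohexenyloxy group (not isolated) | C/C=C(/[O-])O[C@@H]1CCCC(C)=C1C.[Li+] | intermediate
6 | {[(1E)-1-{[(1R)-2,3-dimethylcyclohex-2-en-1-yl]oxy}prop-1-en-1-yl]oxy}trimethylsilane (not isolated) | C/C=C(/O[Si](C)(C)C)O[C@@H]1CCCC(C)=C1C | intermediate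
7 | trimethylsilyl (2R)-2-[(1R)-1,2-dimethylcyclohex-2-en-1-yl]propanoate (not isolated) | C[Si](C)(C)OC(=O)[C@H](C)[C@@]1(C)CCCC=C1C | intermediate
8 | (2R)-2-[(1R)-1,2-dimethylcyclohex-2-en-1-yl]propanoic acid | OC(=O)[C@H](C)[C@@]1(C)CCCC=C1C | intermediate
9 | (2R)-2-[(1R)-1,2-dimethylcyclohex-2-en-1-yl]propanoyl chloride (not isolated) | ClC(=O)[C@H](C)[C@@]1(C)CCCC=C1C | intermediate
10 | (2R)-2-[(1R)-1,2-dimethylcyclohex-2-en-1-yl]-N-methoxy-N-methylpropanamide | CON(C)C(=O)[C@H](C)[C@@]1(C)CCCC=C1C | intermediate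
11 | vinylmagnesium bromide | C=C[Mg]Br | starting material
12 | bromomagnesium alkoxide of the tetrahedral adduct of 10 and 11, epimers at the new carbon (not isolated) | C=CC(O[Mg]Br)(N(C)OC)[C@H](C)[C@@]1(C)CCCC=C1C | intermediate
13 | (4R)-4-[(1R)-1,2-dimethylcyclohex-2-en-1-yl]pent-1-en-3-one | C=CC(=O)[C@H](C)[C@@]1(C)CCCC=C1C | intermediate
14 | (3S,4R)-4-[(1R)-1,2-dimethylcyclohex-2-en-1-yl]pent-1-en-3-ol | O[C@@H](C=C)[C@H](C)[C@@]1(C)CCCC=C1C | intermediate
15 | {[(3S,4R)-4-[(1R)-1,2-dimethylcyclohex-2-en-1-yl]pent-1-en-3-yl]oxy}triethylsilane | CC[Si](CC)(CC)O[C@@H](C=C)[C@H](C)[C@@]1(C)CCCC=C1C | intermediate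
16 | (4R)-3,4-dimethyl-4-{(2R,3S)-3-[(triethylsilyl)oxy]pent-4-en-2-yl}cyclohex-2-en-1-one | CC[Si](CC)(CC)O[C@@H](C=C)[C@H](C)[C@@]1(C)CCC(=O)C=C1C | intermediate
17 | (4R)-4-{(2R,3R,4RS)-4,5-dihydroxy-3-[(triethylsilyl)oxy]pentan-2-yl}-3,4-dimethylcyclohex-2-en-1-one (not isolated) | CC[Si](CC)(CC)O[C@@H](C(O)CO)[C@H](C)[C@@]1(C)CCC(=O)C=C1C | intermediate
18 | (2R,3R)-3-[(1R)-1,2-dimethyl-4-oxocyclohex-2-en-1-yl]-2-[(triethylsilyl)oxy]butanal | CC[Si](CC)(CC)O[C@@H](C=O)[C@H](C)[C@@]1(C)CCC(=O)C=C1C | intermediate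
19 | (2R,3R)-3-[(1R)-4-{[tert-butyl(dimethyl)silyl]oxy}-1-methyl-2-methylidenecyclohex-3-en-1-yl]-2-[(triethylsilyl)oxy]butanal (not isolated) | CC[Si](CC)(CC)O[C@@H](C=O)[C@H](C)[C@@]1(C)CCC(O[Si](C)(C)C(C)(C)C)=CC1=C | intermediate
20 | (4aR,5R,6R,7R)-7-{[tert-butyl(dimethyl)silyl]oxy}-4a,5-dimethyl-6-[(triethylsilyl)oxy]-4,4a,5,6,7,8-hexahydronaphthalen-2(3H)-one | CC[Si](CC)(CC)O[C@H]1[C@H](O[Si](C)(C)C(C)(C)C)CC2=CC(=O)CC[C@]2(C)[C@H]1C | intermediate
21 | (4aR,5R,6R,7R)-7-{[tert-butyl(dimethyl)silyl]oxy}-6-hydroxy-4a,5-dimethyl-4,4a,5,6,7,8-hexahydronaphthalen-2(3H)-one | O[C@H]1[C@H](O[Si](C)(C)C(C)(C)C)CC2=CC(=O)CC[C@]2(C)[C@H]1C | intermediate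
22 | (2S)-2-methylbutan-1-ol | CC[C@H](C)CO | starting material
23 | (2S)-2-methylbutanal | CC[C@H](C)C=O | intermediate
24 | triethyl (E)-4-phosphonocrotonate, ethyl (2E)-4-(diethoxyphosphoryl)but-2-enoate | CCOC(=O)/C=C/CP(=O)(OCC)OCC | starting material
25 | lithium salt of the C4 carbanion of 24 (not isolated) | CCOC(=O)/C=C/[CH-]P(=O)(OCC)OCC.[Li+] | intermediate
26 | ethyl (2E,4E,6S)-6-methylocta-2,4-dienoate | CC[C@H](C)/C=C/C=C/C(=O)OCC | intermediate
27 | lithium (2E,4E,6S)-6-methylocta-2,4-dienoate (not isolated) | CC[C@H](C)/C=C/C=C/C(=O)[O-].[Li+] | intermediate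
28 | (2E,4E,6S)-6-methylocta-2,4-dienoic acid | CC[C@H](C)/C=C/C=C/C(=O)O | intermediate
29 | (2E,4E,6S)-6-methylocta-2,4-dienoic 2,4,6-trichlorobenzoic anhydride (not isolated) | CC[C@H](C)/C=C/C=C/C(=O)OC(=O)c1c(Cl)cc(Cl)cc1Cl | intermediate
30 | (1R,2R,3R,8aR)-3-{[tert-butyl(dimethyl)silyl]oxy}-1,8a-dimethyl-6-oxo-1,2,3,4,6,7,8,8a-octahydronaphthalen-2-yl (2E,4E,6S)-6-methylocta-2,4-dienoate | CC[C@H](C)/C=C/C=C/C(=O)O[C@H]1[C@H](O[Si](C)(C)C(C)(C)C)CC2=CC(=O)CC[C@]2(C)[C@H]1C | intermediate
31 | sodium cross-conjugated dienolate (C7=C8–O⁻) of 30 (not isolated) | CC[C@H](C)/C=C/C=C/C(=O)O[C@H]1[C@H](O[Si](C)(C)C(C)(C)C)CC2=CC([O-])=CC[C@]2(C)[C@H]1C.[Na+] | intermediate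
32 | (1R,2R,3R,7RS,8aR)-3-{[tert-butyl(dimethyl)silyl]oxy}-7-hydroxy-1,8a-dimethyl-6-oxo-1,2,3,4,6,7,8,8a-octahydronaphthalen-2-yl (2E,4E,6S)-6-methylocta-2,4-dienoate | CC[C@H](C)/C=C/C=C/C(=O)O[C@H]1[C@H](O[Si](C)(C)C(C)(C)C)CC2=CC(=O)C(O)C[C@]2(C)[C@H]1C | intermediate
33 | (1R,2R,3R,8aR)-3-{[tert-butyl(dimethyl)silyl]oxy}-1,8a-dimethyl-6,7-dioxo-1,2,3,4,6,7,8,8a-octahydronaphthalen-2-yl (2E,4E,6S)-6-methylocta-2,4-dienoate (not isolated) | CC[C@H](C)/C=C/C=C/C(=O)O[C@H]1[C@H](O[Si](C)(C)C(C)(C)C)CC2=CC(=O)C(=O)C[C@]2(C)[C@H]1C | intermediate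
34 | (1R,2R,3R,8aS)-3-{[tert-butyl(dimethyl)silyl]oxy}-7-hydroxy-1,8a-dimethyl-6-oxo-1,2,3,4,6,8a-hexahydronaphthalen-2-yl (2E,4E,6S)-6-methylocta-2,4-dienoate | CC[C@H](C)/C=C/C=C/C(=O)O[C@H]1[C@H](O[Si](C)(C)C(C)(C)C)CC2=CC(=O)C(O)=C[C@]2(C)[C@H]1C | intermediate
35 | septeremophilane G, (1R,2R,3R,8aS)-3,7-dihydroxy-1,8a-dimethyl-6-oxo-1,2,3,4,6,8a-hexahydronaphthalen-2-yl (2E,4E,6S)-6-methylocta-2,4-dienoate | CC[C@H](C)/C=C/C=C/C(=O)O[C@H]1[C@H](O)CC2=CC(=O)C(O)=C[C@]2(C)[C@H]1C | target

**Step count and risks**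

Total: 18 steps. Longest linear sequence: 15 steps (steps 1–11 and 15–18, from 1 to 35); the side-chain acid 28 takes 3 steps (12–14).

The three steps most likely to fail:

First, step 10 (the proposed ring closure). Deprotonation of the silylated enone at C7, or silyl enol ether formation at the aldehyde with loss of the C3 configuration, may outrun γ-enolisation. The orientation of the activated carbonyl in the closing chair may also be incompletely controlled, which would erode the C2 configuration. The fallback uses known chemistry and sets out from 18. Both carbonyl groups are complexed with aluminium tris(2,6-diphenylphenoxide) in toluene at −78 °C and the C1 methyl group is deprotonated with lithium 2,2,6,6-tetramethylpiperidide in THF. The bulky aluminium phenoxide screens C7 and the aldehyde α-position, so the aluminium dienolate should add through C1 (directed vinylogous aldol addition). This gives the free aldol (4aR,5R,6R,7R)-7-hydroxy-4a,5-dimethyl-6-[(triethylsilyl)oxy]-4,4a,5,6,7,8-hexahydronaphthalen-2(3H)-one F1, which is silylated (t-BuMe2SiOTf, 2,6-lutidine, CH2Cl2, −78 °C) to rejoin the route at 20.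

Second, step 8. Hydrogen abstraction at the C1 methyl group or at the C3–H bond (allylic and α to oxygen), or oxidative loss of the TES group, may compete with oxidation of the C8 methylene. The fallback sets out from 15 and replaces direct C–H oxidation by an epoxide-based 1,3-oxygen transposition:
- mCPBA (NaHCO3, CH2Cl2, 0 °C) should epoxidise only the trisubstituted ring alkene, giving triethyl({(3S,4R)-4-[1,2-dimethyl-7-oxabicyclo[4.1.0]heptan-2-yl]pent-1-en-3-yl}oxy)silane F2. It is drawn with the oxirane anti to the side chain; either face converges.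
- PhSeNa (from (PhSe)2 and NaBH4, EtOH, reflux) opens the oxirane at the less substituted C9 to give the trans hydroxy selenide 1,2-dimethyl-6-(phenylselanyl)-2-{(2R,3S)-3-[(triethylsilyl)oxy]pent-4-en-2-yl}cyclohexan-1-ol F3.
- Oxidative elimination (H2O2, pyridine, THF, 0 °C → rt) can only proceed towards C8 and gives the tertiary allylic alcohol 1,6-dimethyl-6-{(2R,3S)-3-[(triethylsilyl)oxy]pent-4-en-2-yl}cyclohex-2-en-1-ol F4.
- Pyridinium chlorochromate (CH2Cl2, rt) effects the Dauben–Babler oxidative 1,3-transposition and rejoins the route at 16.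

Third, step 16. Proton transfer may convert the kinetic C7 enolate into the extended C1 dienolate, which can expel the C2 silyloxy group, and the enolate may add to the sulfonimine by-product. The fallback sets out from 30 and avoids strong base. α′-Acetoxylation with Mn(OAc)3·2H2O in refluxing benzene should give (1R,2R,3R,7RS,8aR)-7-acetoxy-3-{[tert-butyl(dimethyl)silyl]oxy}-1,8a-dimethyl-6-oxo-1,2,3,4,6,7,8,8a-octahydronaphthalen-2-yl (2E,4E,6S)-6-methylocta-2,4-dienoate F5. Its activated α-keto acetate is then cleaved with K2CO3 in MeOH at 0 °C in preference to the hindered, conjugated dienoate, rejoining the route at 32.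

**Further compounds**

F1 | step 10 | (4aR,5R,6R,7R)-7-hydroxy-4a,5-dimethyl-6-[(triethylsilyl)oxy]-4,4a,5,6,7,8-hexahydronaphthalen-2(3H)-one | CC[Si](CC)(CC)O[C@H]1[C@H](O)CC2=CC(=O)CC[C@]2(C)[C@H]1C
F2 | step 8 | triethyl({(3S,4R)-4-[1,2-dimethyl-7-oxabicyclo[4.1.0]heptan-2-yl]pent-1-en-3-yl}oxy)silane, oxirane anti to the side chain | CC[Si](CC)(CC)O[C@@H](C=C)[C@H](C)[C@@]1(C)CCC[C@@H]2O[C@]12C
F3 | step 8 | 1,2-dimethyl-6-(phenylselanyl)-2-{(2R,3S)-3-[(triethylsilyl)oxy]pent-4-en-2-yl}cyclohexan-1-ol, selanyl trans to hydroxyl | CC[Si](CC)(CC)O[C@@H](C=C)[C@H](C)[C@@]1(C)CCC[C@@H]([Se]c2ccccc2)[C@@]1(O)C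
F4 | step 8 | 1,6-dimethyl-6-{(2R,3S)-3-[(triethylsilyl)oxy]pent-4-en-2-yl}cyclohex-2-en-1-ol | CC[Si](CC)(CC)O[C@@H](C=C)[C@H](C)[C@@]1(C)CCC=C[C@@]1(O)C
F5 | step 16 | (1R,2R,3R,7RS,8aR)-7-acetoxy-3-{[tert-butyl(dimethyl)silyl]oxy}-1,8a-dimethyl-6-oxo-1,2,3,4,6,7,8,8a-octahydronaphthalen-2-yl (2E,4E,6S)-6-methylocta-2,4-dienoate | CC[C@H](C)/C=C/C=C/C(=O)O[C@H]1[C@H](O[Si](C)(C)C(C)(C)C)CC2=CC(=O)C(OC(C)=O)C[C@]2(C)[C@H]1C
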